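The bicycle is numbered C1 (lavandulyl bridgehead), C2–C4 (aroyl β-diketone bridge), C5 (prenyl bridgehead), C6 (CMe2), C7 (CH-prenyl), C8 (CH2), C9 (bridging C=O). The plan cuts C1–C8. Because C4 and C9, both on C5, are oxygenated, ring C1–C2–C3–C4–C5–C9 is taken back to a mirror-symmetric 2,6-dimethoxycyclohexa-2,5-diene whose sp3 carbon C5 carries prenyl and a CMe2–CO–CHN2 arm (C6–C8). One copper-catalysed operation adds carbenoid C8 to one enantiotopic enol ether, and acid then breaks C8–C9. This closes the cyclohexanone ring C1–C8–C7–C6–C5–C9 and sets C5 and C1. The C7 prenyl, C2 carbonyl, C1 lavandulyl and C3 aroyl groups follow.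

Key step: step 5

Assumption: the sense of induction of the Cu–bis(oxazoline) catalyst is not predicted, so the ligand antipode that gives (1S,5S)-11 is to be used; lithiated species made and consumed in one flask are described in the Why lines and carry no number.
Remark: the CIP letters at C1, C5 and the side-chain carbon change along the route only because substituent priorities change; none of these centres is inverted.

Step 1
Reactants: 1 2,6-dimethoxyphenylacetic acid
Product: 3 2-(2,6-dimethoxyphenyl)-2-methylpropanoic acid, via monomethyl carboxylate 2 (not isolated)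
Conditions: LDA (2.2 equiv), THF, 0 °C; MeI (1.05 equiv); LDA (1.3 equiv), DMPU, 0 → 40 °C; MeI (1.5 equiv); aq HCl work-up
Reagents that add atoms: iodomethane, CI
Why: α-Alkylation of a carboxylic acid enediolate, run twice in one flask: LDA forms the dilithio enediolate, MeI methylates it at carbon, and fresh LDA regenerates the enediolate of 2 for the second methylation, so no ester has to be made and cleaved; no stereocentre results.

Step 2
Reactants: 3 2-(2,6-dimethoxyphenyl)-2-methylpropanoic acid
Product: 4 2-(2,6-dimethoxycyclohexa-2,5-dien-1-yl)-2-methylpropanoic acid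
Conditions: Li (6 equiv), NH3(l)/THF, t-BuOH (3 equiv), −78 → −33 °C; NH4Cl; extraction at pH 6, 0 °C, used at once
Reagents that add atoms: none
Why: Birch reduction: the carboxylate is not reduced and the two methoxy groups stay on the remaining double bonds, so hydrogen is added at the ipso and para carbons and the mirror-symmetric 1,4-diene should form without a stereocentre; the cold, buffered work-up keeps the acid from hydrolysing its own enol ethers.

Step 3
Reactants: 4 2-(2,6-dimethoxycyclohexa-2,5-dien-1-yl)-2-methylpropanoic acid; 5 prenyl bromide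
Product: 7 3-[2,6-dimethoxy-1-(3-methylbut-2-en-1-yl)cyclohexa-2,5-dien-1-yl]-3-methylbutan-2-one, via lithium carboxylate 6 (not isolated)
Conditions: t-BuLi (2.3 equiv), THF, −78 → −45 °C; 5 (1.2 equiv), −78 → 0 °C; MeLi (4 equiv), 0 °C → rt; inverse quench into aq NH4Cl
Reagents that add atoms: methyllithium, [Li]C
Why: Metalation–alkylation of a 1,5-dimethoxycyclohexa-1,4-diene at the carbon between the methoxy groups, then ketone synthesis from a lithium carboxylate and MeLi: after carboxylate formation t-BuLi removes the doubly allylic C–H that is acidified by both C–OMe carbons, the pentadienyl anion is alkylated at its central carbon by the SN2-reactive allylic bromide (highest charge density, and relief of strain between the tert-alkyl arm and the methoxy groups), and the hindered carboxylate 6 takes up one MeLi to a dilithio gem-diolate that releases the methyl ketone only on quench; the new quaternary carbon lies on the mirror plane and is not stereogenic.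

Step 4
Reactants: 7 3-[2,6-dimethoxy-1-(3-methylbut-2-en-1-yl)cyclohexa-2,5-dien-1-yl]-3-methylbutan-2-one
Product: 9 1-diazo-3-[2,6-dimethoxy-1-(3-methylbut-2-en-1-yl)cyclohexa-2,5-dien-1-yl]-3-methylbutan-2-one, via trifluoroacetyl diketone 8 (not isolated)
Conditions: LiHMDS, THF, −78 °C; CF3CO2CH2CF3; then MsN3, Et3N, H2O (1 equiv), MeCN, rt
Reagents that add atoms: methanesulfonyl azide, CS(=O)(=O)N=[N+]=[N-]
Why: Detrifluoroacetylative diazo transfer (Claisen trifluoroacetylation, then Regitz-type transfer): the ketone can enolise only toward its methyl group, and the sequence is basic throughout, so the two enol ethers, which an acid chloride route would endanger, are not touched; no stereocentre is involved.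

Step 5
Reactants: 9 1-diazo-3-[2,6-dimethoxy-1-(3-methylbut-2-en-1-yl)cyclohexa-2,5-dien-1-yl]-3-methylbutan-2-one
Product: 11 (1S,5S)-4-methoxy-6,6-dimethyl-5-(3-methylbut-2-en-1-yl)bicyclo[3.3.1]non-3-ene-7,9-dione, via methoxycyclopropane 10 (not isolated)
Conditions: CuOTf·½C6H6 (10 mol %), t-Bu-box (12 mol %, antipode as assumed), toluene, 50 °C, slow addition of 9; then 0.5 M HCl, THF, 0 °C, 10 min
Reagents that add atoms: water, O
Why: Cu(I)–bis(oxazoline) extrudes N2 from 9 to give an electrophilic copper carbenoid at C8, which adds in a [2+1] manner to one of the two enantiotopic methoxy enol ethers (C9=C1) on the ring face that carries the arm, forming bonds C8–C1 and C8–C9 and with them the cyclopropane and the cyclopentanone C5–C6–C7–C8–C9 (5-exo delivery to the nearer alkene carbon C9, bicyclo[3.1.0]hexanone 10). The closest known reaction type is the catalytic asymmetric intramolecular cyclopropanation of α-diazo ketones that desymmetrises 1,1-disubstituted 2,6-dimethoxycyclohexa-2,5-dienes, followed by opening of the donor–acceptor cyclopropane. Dilute acid then heterolyses the push–pull bond C8–C9 (methoxy donor on C9, C7 carbonyl acceptor at C8) and water turns the oxocarbenium ion into the C9 ketone, so the surviving C1–C8 bond completes the six-membered ring C1–C8–C7–C6–C5–C9, in effect a six-membered ring closure by C-alkylation of the enol ether β-carbon C1. C5 becomes stereogenic through the ligand's choice between the two enol ethers, and C1 is tied to C5 because the three-atom tether can only bridge cis, so one catalyst-controlled event sets both bridgeheads. The step needs chemoselectivity for the enol ether over the prenyl alkene, over C–H insertion and over oxonium ylide formation, which the five-membered tether, the much higher nucleophilicity of the enol ether, copper in place of rhodium and the absence of hydrogen on C6 should provide; the second enol ether should outlast the brief acid treatment because its oxocarbenium ion at C4 would sit next to the electron-poor C5 that carries the C9 carbonyl.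

Step 6
Reactants: 11 (1S,5S)-4-methoxy-6,6-dimethyl-5-(3-methylbut-2-en-1-yl)bicyclo[3.3.1]non-3-ene-7,9-dione
Product: 12 (1S,5S)-4-methoxy-6,6-dimethyl-7-methylidene-5-(3-methylbut-2-en-1-yl)bicyclo[3.3.1]non-3-en-9-one
Conditions: Ph3PCH3Br (1.5 equiv), KOt-Bu (1.4 equiv), toluene, 0 → 50 °C
Reagents that add atoms: methyltriphenylphosphonium bromide, C[P+](c1ccccc1)(c1ccccc1)c1ccccc1.[Br-]
Why: Wittig methylenation: only the C7 ketone offers an open (exo) face to the bulky ylide, whereas C9 is shielded by the quaternary C5, its prenyl group and the syn methyl on C6, and the enol ether is inert to the ylide; no stereocentre is affected.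

Step 7
Reactants: 12 (1S,5S)-4-methoxy-6,6-dimethyl-7-methylidene-5-(3-methylbut-2-en-1-yl)bicyclo[3.3.1]non-3-en-9-one; 13 1-bromo-2-methylprop-1-ene
Product: 15 (1R,5S,7R)-4-methoxy-6,6-dimethyl-5,7-bis(3-methylbut-2-en-1-yl)bicyclo[3.3.1]non-3-en-9-one, via alkylborane 14 (not isolated)
Conditions: 9-BBN (1.5 equiv), THF, 0 °C → rt; then 13 (3 equiv), Pd(dppf)Cl2 (5 mol %), AsPh3 (10 mol %), Cs2CO3 (3 equiv), DMF/H2O, 50 °C
Reagents that add atoms: none
Why: Hydroboration followed by B-alkyl Suzuki–Miyaura coupling: 9-BBN should add only to the 1,1-disubstituted alkene (the trisubstituted prenyl and enol ether alkenes and the hindered C9 ketone react far more slowly), with boron on the terminal carbon and hydrogen delivered to C7 from the exo face because the endo face is blocked by the C2–C4 bridge, which sets C7 (R, CH2 endo); the coupling with 13 then completes the prenyl group without involving C7.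

Step 8
Reactants: 15 (1R,5S,7R)-4-methoxy-6,6-dimethyl-5,7-bis(3-methylbut-2-en-1-yl)bicyclo[3.3.1]non-3-en-9-one
Product: 16 (1R,5S,7R)-4-methoxy-6,6-dimethyl-5,7-bis(3-methylbut-2-en-1-yl)bicyclo[3.3.1]non-3-ene-2,9-dione
Conditions: PhI(OAc)2 (3 equiv), t-BuOOH (5 equiv), Cs2CO3 (3 equiv), EtOAc, −20 °C
Reagents that add atoms: tert-butyl hydroperoxide, CC(C)(C)OO
Why: Allylic C–H oxidation by tert-butylperoxyl radicals (known for cyclic enol ethers, which give vinylogous esters): hydrogen should be abstracted at C2 because these C–H bonds are the weakest and most electron-rich (allylic to the methoxy enol ether), whereas both prenyl CH2 groups stand next to fully substituted ring carbons, and the C2 peroxide collapses to the ketone under the carbonate buffer that also protects the enol ether; no stereocentre is touched.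

Step 9
Reactants: 17 (R)-lavandulol
Product: 18 (R)-lavandulyl triflate [(2R)-5-methyl-2-(prop-1-en-2-yl)hex-4-en-1-yl trifluoromethanesulfonate]
Conditions: Tf2O (1.1 equiv), 2,6-lutidine (1.3 equiv), CH2Cl2, −78 °C; cold pentane filtration, used at once
Reagents that add atoms: triflic anhydride, O=S(=O)(OS(=O)(=O)C(F)(F)F)C(F)(F)F
Why: O-Sulfonylation of a primary alcohol with triflic anhydride and a hindered pyridine base at low temperature; the stereocentre is β to the oxygen and takes no part.

Step 10
Reactants: 16 (1R,5S,7R)-4-methoxy-6,6-dimethyl-5,7-bis(3-methylbut-2-en-1-yl)bicyclo[3.3.1]non-3-ene-2,9-dione; 18 (R)-lavandulyl triflate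
Product: 19 (1R,5S,7R)-4-methoxy-6,6-dimethyl-1-[(2S)-5-methyl-2-(prop-1-en-2-yl)hex-4-en-1-yl]-5,7-bis(3-methylbut-2-en-1-yl)bicyclo[3.3.1]non-3-ene-2,9-dione
Conditions: LDA (1.3 equiv), THF, −78 °C; 18 (1.8 equiv), −78 → −30 °C
Reagents that add atoms: none
Why: Bridgehead lithiation–alkylation (known for bicyclo[3.3.1]nonane vinylogous esters with allylic halides and MeI), here with a primary triflate as electrophile: LDA removes the only acidic proton, C1–H between the C2 and C9 carbonyls, and the pyramidal carbanion, which cannot become an O-nucleophile without a bridgehead double bond, should displace triflate from the CH2 of 18; C1 is a bridgehead and keeps its configuration, and the lavandulyl stereocentre is β to the reacting carbon, so, unlike in an aldehyde, it cannot epimerise.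

Step 11
Reactants: 20 3-hydroxybenzoic acid
Product: 21 tert-butyldimethylsilyl 3-[(tert-butyldimethylsilyl)oxy]benzoate
Conditions: TBSCl (2.3 equiv), imidazole (4 equiv), DMF, rt
Reagents that add atoms: tert-butyldimethylsilyl chloride, CC(C)(C)[Si](C)(C)Cl
Why: O-Silylation of both the phenol and the acid; the silyl ester is the handle for the next step.

Step 12
Reactants: 21 tert-butyldimethylsilyl 3-[(tert-butyldimethylsilyl)oxy]benzoate
Product: 22 3-[(tert-butyldimethylsilyl)oxy]benzoyl chloride
Conditions: (COCl)2 (1.2 equiv), DMF (cat.), CH2Cl2, 0 °C → rt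
Reagents that add atoms: oxalyl chloride, O=C(Cl)C(=O)Cl
Why: Direct conversion of a silyl ester into the acid chloride by Vilsmeier-type activation under neutral conditions, which leaves the aryl silyl ether in place.

Step 13
Reactants: 19 (1R,5S,7R)-4-methoxy-6,6-dimethyl-1-[(2S)-5-methyl-2-(prop-1-en-2-yl)hex-4-en-1-yl]-5,7-bis(3-methylbut-2-en-1-yl)bicyclo[3.3.1]non-3-ene-2,9-dione; 22 3-[(tert-butyldimethylsilyl)oxy]benzoyl chloride
Product: 23 (1S,5S,7R)-3-{3-[(tert-butyldimethylsilyl)oxy]benzoyl}-4-methoxy-6,6-dimethyl-1-[(2S)-5-methyl-2-(prop-1-en-2-yl)hex-4-en-1-yl]-5,7-bis(3-methylbut-2-en-1-yl)bicyclo[3.3.1]non-3-ene-2,9-dione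
Conditions: LTMP (3 equiv), THF, −78 °C; 22 (3 equiv), −78 → −40 °C
Reagents that add atoms: none
Why: Vinyl lithiation–acylation of a β-methoxy enone: with both bridgeheads quaternary, LTMP removes C3–H (between C2=O and C4–OMe) and the alkenyllithium is acylated at carbon by acid chloride 22, whose silyl ether offers no acidic or electrophilic site; no stereocentre is affected.

Step 14
Reactants: 23 (1S,5S,7R)-3-{3-[(tert-butyldimethylsilyl)oxy]benzoyl}-4-methoxy-6,6-dimethyl-1-[(2S)-5-methyl-2-(prop-1-en-2-yl)hex-4-en-1-yl]-5,7-bis(3-methylbut-2-en-1-yl)bicyclo[3.3.1]non-3-ene-2,9-dione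
Product: 24 (1R,5R,7R)-2-hydroxy-3-(3-hydroxybenzoyl)-6,6-dimethyl-1-[(2S)-5-methyl-2-(prop-1-en-2-yl)hex-4-en-1-yl]-5,7-bis(3-methylbut-2-en-1-yl)bicyclo[3.3.1]non-2-ene-4,9-dione (CNP0103487.1)
Conditions: LiOH (2 M aq), dioxane, 90 °C; then 1 M HCl to pH 3
Reagents that add atoms: lithium hydroxide, [Li+].[OH-]
Why: Addition–elimination of hydroxide at C4 of the 2-acyl vinylogous ester expels methoxide and gives the enolised tricarbonyl system, the same hot aqueous base removes the aryl silyl group, and the product should sit as a delocalised enolate/phenolate until acidification, which guards it against retro-Claisen loss of the aroyl group; all stereocentres are remote from the reacting atoms.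

Compound list
1 | 2,6-dimethoxyphenylacetic acid | COc1cccc(OC)c1CC(=O)O | starting material
2 | lithium 2-(2,6-dimethoxyphenyl)propanoate (racemic) | COc1cccc(OC)c1C(C)C(=O)[O-].[Li+] | intermediate
3 | 2-(2,6-dimethoxyphenyl)-2-methylpropanoic acid | COc1cccc(OC)c1C(C)(C)C(=O)O | intermediate
4 | 2-(2,6-dimethoxycyclohexa-2,5-dien-1-yl)-2-methylpropanoic acid | COC1=CCC=C(OC)C1C(C)(C)C(=O)O | intermediate
5 | prenyl bromide (1-bromo-3-methylbut-2-ene) | CC(C)=CCBr | starting material
6 | lithium 2-[2,6-dimethoxy-1-(3-methylbut-2-en-1-yl)cyclohexa-2,5-dien-1-yl]-2-methylpropanoate | COC1=CCC=C(OC)C1(CC=C(C)C)C(C)(C)C(=O)[O-].[Li+] | intermediate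
7 | 3-[2,6-dimethoxy-1-(3-methylbut-2-en-1-yl)cyclohexa-2,5-dien-1-yl]-3-methylbutan-2-one | COC1=CCC=C(OC)C1(CC=C(C)C)C(C)(C)C(C)=O | intermediate
8 | 5-[2,6-dimethoxy-1-(3-methylbut-2-en-1-yl)cyclohexa-2,5-dien-1-yl]-1,1,1-trifluoro-5-methylhexane-2,4-dione | COC1=CCC=C(OC)C1(CC=C(C)C)C(C)(C)C(=O)CC(=O)C(F)(F)F | intermediate
9 | 1-diazo-3-[2,6-dimethoxy-1-(3-methylbut-2-en-1-yl)cyclohexa-2,5-dien-1-yl]-3-methylbutan-2-one | COC1=CCC=C(OC)C1(CC=C(C)C)C(C)(C)C(=O)C=[N+]=[N-] | intermediate
10 | methoxycyclopropane: all-cis tricycle with the cyclopropane C1–C8–C9 fused to the cyclopentanone C5–C6–C7–C8–C9 and to the methoxycyclohexene C1–C2–C3=C4–C5–C9; OMe on C4 and C9, prenyl on C5, C1 and C5 configured as in 11 | COC1=CC[C@H]2[C@H]3C(=O)C(C)(C)[C@]1(CC=C(C)C)[C@@]23OC | intermediate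
11 | (1S,5S)-4-methoxy-6,6-dimethyl-5-(3-methylbut-2-en-1-yl)bicyclo[3.3.1]non-3-ene-7,9-dione | [C@@H]12CC(=O)C(C)(C)[C@@](CC=C(C)C)(C(OC)=CC1)C2=O | intermediate
12 | (1S,5S)-4-methoxy-6,6-dimethyl-7-methylidene-5-(3-methylbut-2-en-1-yl)bicyclo[3.3.1]non-3-en-9-one | [C@@H]12CC(=C)C(C)(C)[C@@](CC=C(C)C)(C(OC)=CC1)C2=O | intermediate
13 | 1-bromo-2-methylprop-1-ene | CC(C)=CBr | starting material
14 | alkylborane: 12 with exo H on C7 and an endo CH2–(9-borabicyclo[3.3.1]nonan-9-yl) group on C7; C1 and C5 unchanged | [C@@H]12C[C@@H](CB3C4CCCC3CCC4)C(C)(C)[C@@](CC=C(C)C)(C(OC)=CC1)C2=O | intermediate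
15 | (1R,5S,7R)-4-methoxy-6,6-dimethyl-5,7-bis(3-methylbut-2-en-1-yl)bicyclo[3.3.1]non-3-en-9-one (C7 prenyl endo, cis to the C2–C4 bridge) | [C@@H]12C[C@@H](CC=C(C)C)C(C)(C)[C@@](CC=C(C)C)(C(OC)=CC1)C2=O | intermediate
16 | (1R,5S,7R)-4-methoxy-6,6-dimethyl-5,7-bis(3-methylbut-2-en-1-yl)bicyclo[3.3.1]non-3-ene-2,9-dione | [C@@H]12C[C@@H](CC=C(C)C)C(C)(C)[C@@](CC=C(C)C)(C(OC)=CC1=O)C2=O | intermediate
17 | (R)-lavandulol [(2R)-5-methyl-2-(prop-1-en-2-yl)hex-4-en-1-ol] | C=C(C)[C@@H](CC=C(C)C)CO | starting material
18 | (R)-lavandulyl triflate [(2R)-5-methyl-2-(prop-1-en-2-yl)hex-4-en-1-yl trifluoromethanesulfonate] | C=C(C)[C@@H](CC=C(C)C)COS(=O)(=O)C(F)(F)F | intermediate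
19 | (1R,5S,7R)-4-methoxy-6,6-dimethyl-1-[(2S)-5-methyl-2-(prop-1-en-2-yl)hex-4-en-1-yl]-5,7-bis(3-methylbut-2-en-1-yl)bicyclo[3.3.1]non-3-ene-2,9-dione | C=C(C)[C@@H](CC=C(C)C)C[C@@]12C[C@@H](CC=C(C)C)C(C)(C)[C@@](CC=C(C)C)(C(OC)=CC1=O)C2=O | intermediate
20 | 3-hydroxybenzoic acid | O=C(O)c1cccc(O)c1 | starting material
21 | tert-butyldimethylsilyl 3-[(tert-butyldimethylsilyl)oxy]benzoate | CC(C)(C)[Si](C)(C)Oc1cccc(c1)C(=O)O[Si](C)(C)C(C)(C)C | intermediate
22 | 3-[(tert-butyldimethylsilyl)oxy]benzoyl chloride | CC(C)(C)[Si](C)(C)Oc1cccc(c1)C(=O)Cl | intermediate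
23 | (1S,5S,7R)-3-{3-[(tert-butyldimethylsilyl)oxy]benzoyl}-4-methoxy-6,6-dimethyl-1-[(2S)-5-methyl-2-(prop-1-en-2-yl)hex-4-en-1-yl]-5,7-bis(3-methylbut-2-en-1-yl)bicyclo[3.3.1]non-3-ene-2,9-dione | C=C(C)[C@@H](CC=C(C)C)C[C@@]12C[C@@H](CC=C(C)C)C(C)(C)[C@@](CC=C(C)C)(C(OC)=C(C(=O)c3cccc(O[Si](C)(C)C(C)(C)C)c3)C1=O)C2=O | intermediate
24 | (1R,5R,7R)-2-hydroxy-3-(3-hydroxybenzoyl)-6,6-dimethyl-1-[(2S)-5-methyl-2-(prop-1-en-2-yl)hex-4-en-1-yl]-5,7-bis(3-methylbut-2-en-1-yl)bicyclo[3.3.1]non-2-ene-4,9-dione (CNP0103487.1) | C=C(C)[C@@H](CC=C(C)C)C[C@@]12C[C@@H](CC=C(C)C)C(C)(C)[C@@](CC=C(C)C)(C(=O)C(C(=O)c3cccc(O)c3)=C1O)C2=O | target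

Total step count: 14. Longest linear sequence: 11 steps (steps 1–8, 10, 13, 14, from 1).

Steps most likely to fail

Step 5. The ligand may discriminate too weakly between the two enantiotopic enol ethers, or the simple keto carbenoid may be diverted to the prenyl alkene or to an oxonium ylide. The fallback sets out from 7 and comes back at 11; it uses an acceptor/acceptor carbenoid, the substrate class for which this copper-catalysed cyclopropanation is most selective, and removes the extra acceptor afterwards. The lithium enolate of 7 (LiHMDS, 2.2 equiv, THF, −78 °C) would be C-sulfonylated with benzenesulfonyl fluoride to the β-keto sulfone F1. Regitz diazo transfer (p-ABSA, Et3N, MeCN) would give the α-diazo-β-keto sulfone F2. Cu(I)–bis(oxazoline) cyclopropanation would give the sulfonyl methoxycyclopropane F3, which dilute acid opens in the same flask to the 8-phenylsulfonyl diketone F4. Reductive desulfonylation (SmI2, THF–MeOH, −78 °C) would return 11.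

Step 3. Deprotonation of the hindered doubly allylic C–H may be incomplete, or the pentadienyl anion may be alkylated at a terminal carbon and not at the congested central one. The fallback sets out from 5 and comes back at 6; it makes the quaternary carbon before the gem-dimethyl group, so that both alkylations at the ring use an unhindered CH2 electrophile. Commercial 1,5-dimethoxycyclohexa-1,4-diene F5 would be lithiated (t-BuLi, THF, −78 °C) and alkylated with 5 to the 6-prenyl diene F6. A second lithiation and alkylation with lithium iodoacetate would give the lithium dienylacetate F7. Two successive enediolate methylations (LDA, MeI; LDA, DMPU, MeI), passing through the monomethyl carboxylate F8, would give 6, which is treated with MeLi as in step 3.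

Step 10. The bridgehead carbanion may act as a base and eliminate triflate (the β-hydrogen of 18 is allylic), or the homoallylic triflate may ionise before SN2 attack. The fallback sets out from 16 and 17 and comes back at 19; it forms the C1–C bond by carbonyl addition and removes the oxygen afterwards. Dess–Martin oxidation of 17 (NaHCO3, CH2Cl2, 0 °C) would give (R)-lavandulal F9, used at once. The bridgehead lithium derivative of 16 (LDA, THF, −78 °C) would add to F9 to give the bridgehead aldol F10 as a mixture at the carbinol carbon. Phenyl chlorothionoformate, pyridine and DMAP would give the O-phenyl thiocarbonate F11. Barton–McCombie reduction (Bu3SnH, 0.5 M, AIBN, toluene, 80 °C) would give 19; the high stannane concentration is meant to trap the secondary radical before homoallyl or 1,2-acyl rearrangement.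

Further compounds
F1 | step 5 | β-keto sulfone: 3-[2,6-dimethoxy-1-(3-methylbut-2-en-1-yl)cyclohexa-2,5-dien-1-yl]-3-methyl-1-(phenylsulfonyl)butan-2-one | COC1=CCC=C(OC)C1(CC=C(C)C)C(C)(C)C(=O)CS(=O)(=O)c1ccccc1
F2 | step 5 | α-diazo-β-keto sulfone: 1-diazo-3-[2,6-dimethoxy-1-(3-methylbut-2-en-1-yl)cyclohexa-2,5-dien-1-yl]-3-methyl-1-(phenylsulfonyl)butan-2-one | COC1=CCC=C(OC)C1(CC=C(C)C)C(C)(C)C(=O)C(=[N+]=[N-])S(=O)(=O)c1ccccc1
F3 | step 5 | sulfonyl methoxycyclopropane: 10 with phenylsulfonyl in place of H on C8 | COC1=CC[C@H]2[C@@]3(S(=O)(=O)c4ccccc4)C(=O)C(C)(C)[C@]1(CC=C(C)C)[C@@]23OC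
F4 | step 5 | 8-phenylsulfonyl diketone: 11 with phenylsulfonyl on C8 (C1 and C5 as in 11, C8 epimers) | [C@@H]12C(S(=O)(=O)c3ccccc3)C(=O)C(C)(C)[C@@](CC=C(C)C)(C(OC)=CC1)C2=O
F5 | step 3 | 1,5-dimethoxycyclohexa-1,4-diene | COC1=CCC=C(OC)C1
F6 | step 3 | 6-prenyl diene: 1,5-dimethoxy-6-(3-methylbut-2-en-1-yl)cyclohexa-1,4-diene | COC1=CCC=C(OC)C1CC=C(C)C
F7 | step 3 | lithium dienylacetate: lithium 2-[2,6-dimethoxy-1-(3-methylbut-2-en-1-yl)cyclohexa-2,5-dien-1-yl]acetate | COC1=CCC=C(OC)C1(CC=C(C)C)CC(=O)[O-].[Li+]
F8 | step 3 | monomethyl carboxylate: lithium 2-[2,6-dimethoxy-1-(3-methylbut-2-en-1-yl)cyclohexa-2,5-dien-1-yl]propanoate (racemic) | COC1=CCC=C(OC)C1(CC=C(C)C)C(C)C(=O)[O-].[Li+]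
F9 | step 10 | (R)-lavandulal [(2R)-5-methyl-2-(prop-1-en-2-yl)hex-4-enal] | C=C(C)[C@@H](CC=C(C)C)C=O
F10 | step 10 | bridgehead aldol: 16 carrying CH(OH)–CH(isopropenyl)–CH2–CH=CMe2 on C1 (carbinol epimers) | C=C(C)[C@@H](CC=C(C)C)C(O)[C@@]12C[C@@H](CC=C(C)C)C(C)(C)[C@@](CC=C(C)C)(C(OC)=CC1=O)C2=O
F11 | step 10 | O-phenyl thiocarbonate of F10 | C=C(C)[C@@H](CC=C(C)C)C(OC(=S)Oc3ccccc3)[C@@]12C[C@@H](CC=C(C)C)C(C)(C)[C@@](CC=C(C)C)(C(OC)=CC1=O)C2=O
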